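A direct plan would set C7 and C8 (megaphone numbering: C1 ketone, C4 methoxy carbon, C6 quaternary carbon, C7 carbinol, C8 methyl-bearing carbon) by syn-crotylation of 3,4,5-trimethoxybenzaldehyde, convert the adduct into the cis-γ-lactone A1, alkylate its enolate twice to the quaternary lactone A2, methylenate the lactone carbonyl, close the carbocycle by enol ether–acetal cyclisation to the dienol ether A3, and introduce the C4 methoxy group last by oxidation. Its weakest steps would be:
- the late oxidative 1,4-dimethoxylation of A3, which lacks close precedent and would have to spare a trimethoxyarene and an allyl group while setting C4;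
- the acid-mediated cyclisation–elimination that delivers A3, a hydrolysis-prone dienol ether and a 1,5-diene open to Cope rearrangement;
- the hydroboration, oxidative lactonisation and methylenation steps, which add length but no complexity.

With C7 as an aldehyde and the enone of the cyclohexenone ring read as a C1=C2 alkene, C7–C8–C6–C1=C2 is a γ,δ-unsaturated aldehyde, the Claisen retron. The route therefore makes the most hindered bond, C6–C8, by rearranging the (E)-propenyl ether of cis-3-allyl-5-methoxycyclohex-2-enol: one chair transition state creates quaternary C6 and tertiary C8, turns the ring oxygen into the C7 aldehyde and shifts the ring alkene. The ring is bought, not closed, and carries the C4 methoxy group from step 2; C7 follows by Felkin aryl addition, the enone by a regiospecific singlet-oxygen ene reaction. Lactone template, methylenation, dienol ether and late C4 oxidation all disappear.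

Key step: step 7

Remark (assumption): in step 1 the enantiomer of the ferrocenyl diphosphine is the one that gives the (S)-boronate 3; should the stated ligand favour R, its mirror image is used.
Remark: the descriptor of the methoxy-bearing carbon changes between S and R along the route through CIP priorities alone; its geometry is never touched after step 1.

Step 1
Reactants: 1 cyclohex-2-en-1-one; 2 bis(pinacolato)diboron
Product: 4 (S)-3-hydroxycyclohexan-1-one, via boronate 3 (not isolated)
Conditions: CuCl (3 mol %), NaOt-Bu (6 mol %), (R)-1-[(S)-2-(diphenylphosphino)ferrocenyl]ethyldicyclohexylphosphine (4 mol %), MeOH (2 equiv), THF, rt; then 30 % H2O2, pH 7 phosphate buffer, 0 °C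
Reagents that add atoms: bis(pinacolato)diboron (2), CC1(C)OB(OC1(C)C)B1OC(C)(C)C(C)(C)O1 (boron, in 3 only); hydrogen peroxide, OO
Why: Copper-catalysed enantioselective conjugate borylation followed by stereoretentive peroxide oxidation of the C–B bond: the diphosphine–CuBpin complex adds to one enantiotopic face of the enone, which fixes as S the carbon that becomes C4 of megaphone.

Step 2
Reactants: 4 (S)-3-hydroxycyclohexan-1-one; 5 iodomethane
Product: 6 (S)-3-methoxycyclohexan-1-one
Conditions: MeI (5 equiv), Ag2O (1.5 equiv), 4 Å MS, CH2Cl2, rt, dark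
Reagents that add atoms: iodomethane (5), CI
Why: Purdie methylation (Ag2O-assisted Williamson etherification) runs without soluble base, so the β-hydroxy ketone is etherified without E1cB loss of the oxygen and the stereocentre is not touched.

Step 3
Reactants: 6 (S)-3-methoxycyclohexan-1-one
Product: 9 (S)-5-methoxycyclohex-2-en-1-one, via lithium enolate 7 (not isolated), via silyl enol ether 8 (not isolated)
Conditions: LDA (1.1 equiv), THF, −78 °C; Me3SiCl; then Pd(OAc)2 (1.0 equiv), MeCN, rt
Reagents that add atoms: LDA, CC(C)N([Li])C(C)C (lithium, in 7 only); chlorotrimethylsilane, C[Si](C)(C)Cl (silicon, in 8 only)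
Why: Saegusa–Ito dehydrogenation: LDA should remove kinetically a proton of the CH2 remote from the methoxy group (the CH2 between C=O and C–OMe is more hindered), the trapped silyl enol ether is oxidised by Pd(OAc)2 through β-hydride loss, and the stereocentre is not involved.

Step 4
Reactants: 9 (S)-5-methoxycyclohex-2-en-1-one; 10 allylmagnesium bromide
Product: 12 (5S)-5-methoxy-1-(prop-2-en-1-yl)cyclohex-2-en-1-ol (both C1 epimers), via bromomagnesium alkoxide 11 (not isolated)
Conditions: allylMgBr (1.2 equiv, 1.0 M in Et2O), THF, −78 °C; H2O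
Reagents that add atoms: allylmagnesium bromide (10), C=CC[Mg]Br
Why: 1,2-Addition of an allyl Grignard reagent (six-membered allyl-transfer transition state, faster than enolisation at −78 °C) places the allyl group on the carbon that becomes C6; the new carbinol centre is destroyed in step 5, so both epimers serve.

Step 5
Reactants: 12 (5S)-5-methoxy-1-(prop-2-en-1-yl)cyclohex-2-en-1-ol
Product: 15 (R)-5-methoxy-3-(prop-2-en-1-yl)cyclohex-2-en-1-one, via chlorochromate ester 13 (not isolated), via transposed chlorochromate ester 14 (not isolated)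
Conditions: pyridinium chlorochromate (2 equiv), 4 Å MS, CH2Cl2, rt
Reagents that add atoms: pyridinium chlorochromate, [O-][Cr](=O)(=O)Cl.c1cc[nH+]cc1 (the carbonyl oxygen)
Why: Babler–Dauben oxidative transposition: the chlorochromate ester of the tertiary allylic alcohol undergoes a [3,3] shift to the secondary ester, which is oxidised to the β-allyl enone; the methoxy stereocentre is not touched.

Step 6
Reactants: 15 (R)-5-methoxy-3-(prop-2-en-1-yl)cyclohex-2-en-1-one
Product: 17 (1R,5R)-5-methoxy-3-(prop-2-en-1-yl)cyclohex-2-en-1-ol (cis), via catechol borate 16 (not isolated)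
Conditions: (S)-2-methyl-CBS-oxazaborolidine (15 mol %), catecholborane (1.6 equiv), toluene, −78 °C; then MeOH, aq. NaOH wash
Reagents that add atoms: catecholborane, [H]B1Oc2ccccc2O1 (boron, in 16 only)
Why: Corey–Bakshi–Shibata reduction: the (S)-oxazaborolidine binds the ketone with the alkenyl arm as the large group and delivers hydride to give the 1R carbinol, cis to the methoxy group and expected to be the isomer that axial hydride delivery also favours; catecholborane should not hydroborate the allyl group at −78 °C.

Step 7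
Reactants: 17 (1R,5R)-5-methoxy-3-(prop-2-en-1-yl)cyclohex-2-en-1-ol; 18 (E)-1-iodoprop-1-ene
Product: 20 (2S)-2-[(1S,5S)-5-methoxy-1-(prop-2-en-1-yl)cyclohex-2-en-1-yl]propanal, via propenyl ether 19 (not isolated)
Conditions: 18 (2 equiv), CuI (10 mol %), 3,4,7,8-tetramethyl-1,10-phenanthroline (20 mol %), Cs2CO3 (1.5 equiv), toluene, 80 °C, sealed tube; filter through Celite; then toluene, 120 °C
Reagents that add atoms: (E)-1-iodoprop-1-ene (18), C/C=C/I
Why: Copper-catalysed C–O coupling of the alkoxide of 17 with the vinyl iodide (E geometry retained) gives allyl vinyl ether 19, which on heating undergoes a concerted suprafacial [3,3] shift (aliphatic Claisen rearrangement; the copper-catalysed vinylation–Claisen domino is the closest known reaction type) in which the cyclohexene is the allyl component, so the C2–O bond is traded for the C6–C8 bond, the alkene moves to C1=C2 and the ring oxygen becomes the C7 aldehyde oxygen. No ring is closed. C6 is controlled by the allylic C–O bond: the new bond must form on the face that carried the oxygen, which in 17 is cis to the C4 methoxy group, so the side chain ends cis to OMe and the allyl group trans to it. C8 is controlled by the E enol ether geometry read through a chair transition state with the methyl group pseudo-equatorial, which gives 8S next to this C6. The step needs chair over boat, and the substrate should secure it because a boat would eclipse the methyl group and hydrogen on C8 with the allyl group and ring CH2 on the fully substituted terminus C6, whereas the chair only places the small C7–H over the ring. Removing the base before heating and the 120 °C ceiling guard C8 against epimerisation and the 1,5-diene product against Cope rearrangement.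

Step 8
Reactants: 20 (2S)-2-[(1S,5S)-5-methoxy-1-(prop-2-en-1-yl)cyclohex-2-en-1-yl]propanal; 21 (3,4,5-trimethoxyphenyl)magnesium bromide
Product: 23 (1R,2S)-2-[(1S,5S)-5-methoxy-1-(prop-2-en-1-yl)cyclohex-2-en-1-yl]-1-(3,4,5-trimethoxyphenyl)propan-1-ol, via bromomagnesium alkoxide 22 (not isolated)
Conditions: 21 (1.3 equiv, 0.5 M in THF), THF, −78 to −40 °C; H2O
Reagents that add atoms: (3,4,5-trimethoxyphenyl)magnesium bromide (21), COc1cc([Mg]Br)cc(OC)c1OC
Why: Felkin–Anh-controlled Grignard addition to an α-chiral aldehyde: the bond from C8 to quaternary C6 stands anti to the incoming aryl group, which passes the small hydrogen, so the 7R carbinol (7,8-syn) should form; no other electrophilic group is present.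

Step 9
Reactants: 23 (1R,2S)-2-[(1S,5S)-5-methoxy-1-(prop-2-en-1-yl)cyclohex-2-en-1-yl]-1-(3,4,5-trimethoxyphenyl)propan-1-ol
Product: 26 megaphone, via hydroperoxide 24 (not isolated), via peracetate 25 (not isolated)
Conditions: O2, tetraphenylporphyrin (1 mol %), visible light, CH2Cl2, 0 °C; then Ac2O (1.3 equiv), pyridine (3 equiv), 0 °C to rt
Reagents that add atoms: dioxygen, O=O; acetic anhydride, CC(=O)OC(C)=O (acetyl, in 25 only)
Why: Schenck ene reaction followed by Kornblum–DeLaMare-type dehydration: singlet oxygen can only abstract an allylic hydrogen from C3 because C6 is quaternary, so oxygen enters at C1 and the alkene moves to C2=C3 while the monosubstituted allyl group and the arene should stay inert, and the hydroperoxide, acetylated in preference to the hindered C7 hydroxyl, loses acetic acid to give the enone; no stereocentre is touched.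

## Compound list
1 | cyclohex-2-en-1-one | O=C1C=CCCC1 | starting material
2 | bis(pinacolato)diboron | CC1(C)OB(OC1(C)C)B1OC(C)(C)C(C)(C)O1 | starting material
3 | (S)-3-(4,4,5,5-tetramethyl-1,3,2-dioxaborolan-2-yl)cyclohexan-1-one | O=C1CCC[C@H](B2OC(C)(C)C(C)(C)O2)C1 | intermediate
4 | (S)-3-hydroxycyclohexan-1-one | O=C1CCC[C@H](O)C1 | intermediate
5 | iodomethane | CI | starting material
6 | (S)-3-methoxycyclohexan-1-one | O=C1CCC[C@H](OC)C1 | intermediate
7 | lithium enolate of 6, lithium (5S)-5-methoxycyclohex-1-en-1-olate | [Li]OC1=CCC[C@H](OC)C1 | intermediate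
8 | trimethyl{[(5S)-5-methoxycyclohex-1-en-1-yl]oxy}silane | C[Si](C)(C)OC1=CCC[C@H](OC)C1 | intermediate
9 | (S)-5-methoxycyclohex-2-en-1-one | O=C1C=CC[C@H](OC)C1 | intermediate
10 | allylmagnesium bromide | C=CC[Mg]Br | starting material
11 | bromomagnesium alkoxide of 12 | C=CCC1(O[Mg]Br)C=CC[C@H](OC)C1 | intermediate
12 | (5S)-5-methoxy-1-(prop-2-en-1-yl)cyclohex-2-en-1-ol (C1 epimers) | C=CCC1(O)C=CC[C@H](OC)C1 | intermediate
13 | chlorochromate ester of 12 | C=CCC1(O[Cr](=O)(=O)Cl)C=CC[C@H](OC)C1 | intermediate
14 | (5R)-5-methoxy-3-(prop-2-en-1-yl)cyclohex-2-en-1-yl chlorochromate (C1 epimers) | Cl[Cr](=O)(=O)OC1C=C(CC=C)C[C@@H](OC)C1 | intermediate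
15 | (R)-5-methoxy-3-(prop-2-en-1-yl)cyclohex-2-en-1-one | O=C1C=C(CC=C)C[C@@H](OC)C1 | intermediate
16 | catechol borate ester of 17 | c1ccc2OB(O[C@H]3C=C(CC=C)C[C@@H](OC)C3)Oc2c1 | intermediate
17 | (1R,5R)-5-methoxy-3-(prop-2-en-1-yl)cyclohex-2-en-1-ol (cis) | O[C@H]1C=C(CC=C)C[C@@H](OC)C1 | intermediate
18 | (E)-1-iodoprop-1-ene | C/C=C/I | starting material
19 | (3R,5R)-5-methoxy-3-[(E)-prop-1-en-1-yloxy]-1-(prop-2-en-1-yl)cyclohex-1-ene | C/C=C/O[C@H]1C=C(CC=C)C[C@@H](OC)C1 | intermediate
20 | (2S)-2-[(1S,5S)-5-methoxy-1-(prop-2-en-1-yl)cyclohex-2-en-1-yl]propanal | C=CC[C@]1([C@H](C)C=O)C[C@@H](OC)CC=C1 | intermediate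
21 | (3,4,5-trimethoxyphenyl)magnesium bromide | COc1cc([Mg]Br)cc(OC)c1OC | starting material
22 | bromomagnesium alkoxide of 23 | C=CC[C@]1([C@H](C)[C@@H](O[Mg]Br)c2cc(OC)c(OC)c(OC)c2)C[C@@H](OC)CC=C1 | intermediate
23 | (1R,2S)-2-[(1S,5S)-5-methoxy-1-(prop-2-en-1-yl)cyclohex-2-en-1-yl]-1-(3,4,5-trimethoxyphenyl)propan-1-ol | C=CC[C@]1([C@H](C)[C@@H](O)c2cc(OC)c(OC)c(OC)c2)C[C@@H](OC)CC=C1 | intermediate
24 | (1R,2S)-2-[(1R,5R)-2-hydroperoxy-5-methoxy-1-(prop-2-en-1-yl)cyclohex-3-en-1-yl]-1-(3,4,5-trimethoxyphenyl)propan-1-ol (epimers at the hydroperoxy carbon) | C=CC[C@]1([C@H](C)[C@@H](O)c2cc(OC)c(OC)c(OC)c2)C[C@@H](OC)C=CC1OO | intermediate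
25 | peracetate of 24 | C=CC[C@]1([C@H](C)[C@@H](O)c2cc(OC)c(OC)c(OC)c2)C[C@@H](OC)C=CC1OOC(C)=O | intermediate
26 | megaphone, (4R,6R)-6-[(1R,2S)-1-hydroxy-1-(3,4,5-trimethoxyphenyl)propan-2-yl]-4-methoxy-6-(prop-2-en-1-yl)cyclohex-2-en-1-one | C=CC[C@]1([C@H](C)[C@@H](O)c2cc(OC)c(OC)c(OC)c2)C[C@@H](OC)C=CC1=O | target

Total step count: 9. Longest linear sequence: 9 steps (from cyclohex-2-en-1-one).

Steps most likely to fail:

1. Step 7. Partial passage through a boat transition state, or epimerisation of the α-branched aldehyde by the carbonate base, would erode control at C8; the hindered secondary alkoxide may also couple slowly. Fallback: C8 is taken out of the rearrangement and set by an auxiliary. From 17, vinyl exchange with ethyl vinyl ether under Hg(OAc)2 catalysis gives the vinyl ether F1, whose Claisen rearrangement at 110 °C gives the C8-unsubstituted aldehyde F2, with C6 set by the same suprafacial transfer. Pinnick oxidation (NaClO2, NaH2PO4, 2-methylbut-2-ene) gives the acid F3. Pivaloyl chloride and Et3N, then lithiated (S)-4-benzyl-1,3-oxazolidin-2-one, give the imide F4. NaN(SiMe3)2 and MeI methylate the chelated Z-enolate on the face away from the benzyl group to give the 8S imide F5. LiBH4 releases the alcohol F6, and Dess–Martin oxidation returns to 20.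

2. Step 9. The ene reaction at an alkene next to a quaternary carbon is slow, so that oxidation at the electron-rich arene, allylic hydroperoxide rearrangement or acetylation of the C7 hydroxyl may compete. Fallback: the oxygenation is moved ahead of the aryl addition. From 20, the same photo-oxygenation gives the hydroperoxide F9, and Ac2O with pyridine dehydrates it to the enone aldehyde F10. Reagent 21 at −78 °C then adds to the aldehyde, far faster than to the hindered conjugated ketone, and gives megaphone 26 through the bromomagnesium alkoxide F11.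

3. Step 8. Erosion of the Felkin preference at the hindered aldehyde would give a mixture at C7. Fallback: C7 is set by reagent control instead. From the mixture of 23 and its C7 epimer, Dess–Martin oxidation gives the aryl ketone F7. Reduction with catecholborane and 2-methyl-CBS-oxazaborolidine (enantiomer chosen for the 7R carbinol), the aryl group taking the large-group position, returns to 23 through the catechol borate F8.

Further compounds
F1 | step 7 | (3R,5R)-3-(ethenyloxy)-5-methoxy-1-(prop-2-en-1-yl)cyclohex-1-ene | C=CO[C@H]1C=C(CC=C)C[C@@H](OC)C1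
F2 | step 7 | 2-[(1R,5S)-5-methoxy-1-(prop-2-en-1-yl)cyclohex-2-en-1-yl]acetaldehyde | C=CC[C@]1(CC=O)C[C@@H](OC)CC=C1
F3 | step 7 | 2-[(1R,5S)-5-methoxy-1-(prop-2-en-1-yl)cyclohex-2-en-1-yl]acetic acid | C=CC[C@]1(CC(=O)O)C[C@@H](OC)CC=C1
F4 | step 7 | (4S)-4-benzyl-3-{2-[(1R,5S)-5-methoxy-1-(prop-2-en-1-yl)cyclohex-2-en-1-yl]acetyl}-1,3-oxazolidin-2-one | C=CC[C@]1(CC(=O)N2[C@@H](Cc3ccccc3)COC2=O)C[C@@H](OC)CC=C1
F5 | step 7 | (4S)-4-benzyl-3-{(2S)-2-[(1S,5S)-5-methoxy-1-(prop-2-en-1-yl)cyclohex-2-en-1-yl]propanoyl}-1,3-oxazolidin-2-one | C=CC[C@]1([C@H](C)C(=O)N2[C@@H](Cc3ccccc3)COC2=O)C[C@@H](OC)CC=C1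
F6 | step 7 | (2S)-2-[(1S,5S)-5-methoxy-1-(prop-2-en-1-yl)cyclohex-2-en-1-yl]propan-1-ol | C=CC[C@]1([C@H](C)CO)C[C@@H](OC)CC=C1
F7 | step 8 | (2S)-2-[(1S,5S)-5-methoxy-1-(prop-2-en-1-yl)cyclohex-2-en-1-yl]-1-(3,4,5-trimethoxyphenyl)propan-1-one | C=CC[C@]1([C@H](C)C(=O)c2cc(OC)c(OC)c(OC)c2)C[C@@H](OC)CC=C1
F8 | step 8 | catechol borate ester of 23 | C=CC[C@]1([C@H](C)[C@@H](OB2Oc3ccccc3O2)c2cc(OC)c(OC)c(OC)c2)C[C@@H](OC)CC=C1
F9 | step 9 | (2S)-2-[(1R,5R)-2-hydroperoxy-5-methoxy-1-(prop-2-en-1-yl)cyclohex-3-en-1-yl]propanal (epimers at the hydroperoxy carbon) | C=CC[C@]1([C@H](C)C=O)C[C@@H](OC)C=CC1OO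
F10 | step 9 | (2S)-2-[(1R,5R)-5-methoxy-2-oxo-1-(prop-2-en-1-yl)cyclohex-3-en-1-yl]propanal | C=CC[C@]1([C@H](C)C=O)C[C@@H](OC)C=CC1=O
F11 | step 9 | bromomagnesium alkoxide of megaphone | C=CC[C@]1([C@H](C)[C@@H](O[Mg]Br)c2cc(OC)c(OC)c(OC)c2)C[C@@H](OC)C=CC1=O
A1 | direct plan | (4S,5R)-4-methyl-5-(3,4,5-trimethoxyphenyl)oxolan-2-one | O=C1C[C@H](C)[C@H](c2cc(OC)c(OC)c(OC)c2)O1
A2 | direct plan | (3S,4S,5R)-3-(3,3-dimethoxypropyl)-4-methyl-3-(prop-2-en-1-yl)-5-(3,4,5-trimethoxyphenyl)oxolan-2-one | O=C1[C@](CC=C)(CCC(OC)OC)[C@H](C)[C@H](c2cc(OC)c(OC)c(OC)c2)O1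
A3 | direct plan | (2R,3S,3aR)-3-methyl-3a-(prop-2-en-1-yl)-2-(3,4,5-trimethoxyphenyl)-2,3,3a,4-tetrahydro-1-benzofuran | C=CC[C@]12CC=CC=C1O[C@@H](c1cc(OC)c(OC)c(OC)c1)[C@H]2C
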